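Late in the dusk run target stands still at 41.0 %. Late in the winter run, with half the partner, it stands at 57.7 %, which is higher.

| flask | substrate | partner | remark | time |
|---|---|---|---|---|
| dusk | 0.010 M | 0.015 M | run made earlier |  |
| spring | 0.0050 M | 0.015 M | run made earlier |  |
| midnight | 0.0075 M | 0.015 M | run made earlier |  |
| winter | 0.010 M | 0.0075 M | run made earlier |  |
| alpha | 0.010 M | 0.0150 M | one stirred flow tank at steady state, fed with the mixture as stated, mean residence time 4.0 h |  |
| delta | 0.010 M | 0.0150 M | a closed flask charged with all of it at once and left for 4.0 h | 4.0 h |
| zeta | 0.010 M | 0.0150 M (fed, over 3.20 h) | all but partner at the start; partner goes in evenly over 3.20 h, the run ends at 4.0 h | 4.0 h |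
| theta | 0.010 M (fed, over 3.20 h) | 0.0150 M | all but substrate at the start; substrate goes in evenly over 3.20 h, the run ends at 4.0 h | 4.0 h |

| run | time / h | target / % |
|---|---|---|
| dusk | 0.333 | 27.2 |
| dusk | 0.667 | 35.2 |
| dusk | 1.00 | 38.0 |
| dusk | 1.33 | 39.3 |
| dusk | 1.50 | 39.7 |
| dusk | 2.00 | 40.0 |
| dusk | 2.50 | 41.0 |
| spring | 0.667 | 31.4 |
| spring | 1.33 | 35.7 |
| spring | 2.00 | 36.6 |
| spring | 3.00 | 37.4 |
| spring | 4.00 | 37.6 |
| spring | 5.00 | 38.3 |
| midnight | 0.667 | 33.6 |
| midnight | 1.33 | 37.8 |
| midnight | 2.00 | 38.1 |
| midnight | 3.00 | 38.4 |
| midnight | 4.00 | 40.0 |
| midnight | 5.00 | 40.0 |
| winter | 0.417 | 43.2 |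
| winter | 1.33 | 54.3 |
| winter | 2.00 | 55.7 |
| winter | 3.00 | 57.3 |
| winter | 5.00 | 57.7 |

(scatter of a reading: 0.5 percentage points)

- the set-up with the highest amount of target at the outlet or at the end, in percent of the substrate put in ("none" if the first two lie within 2 percentage points) (alpha / delta / zeta / theta / none)
- amount of target at the outlet or at the end, in percent of the substrate put in, alpha
- amount of target at the outlet or at the end, in percent of the substrate put in, delta
- amount of target at the outlet or at the end, in percent of the substrate put in, zeta
- amount of target at the outlet or at the end, in percent of the substrate put in, theta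

- the stated concentrations are those of everything mixed, before any reaction; amounts are the same in each set-up
- reactions considered so far: target <-> isomer of the product; substrate <-> intermediate A; intermediate B -> decomposed reagent; substrate -> intermediate C; intermediate C -> target; intermediate A <-> intermediate D; substrate -> target; substrate + partner <-> intermediate B
- the feed brings no volume worth counting
- the earlier runs were made in a closed, stirred flask

My own reckoning counts partner in charges of substrate. Suppose each substrate lost takes one partner with it, and count target alone as kept. Then the kept share equals a constant times the logarithm of partner's start level over its end level. The dusk plateau gives that constant as 0.820, and the winter plateau gives 0.695. I carry their mean, 0.758, as a reading. This is the even-split level, the partner level at which substrate divides equally between loss and keeping, a selectivity factor. At partner level p, lost over kept is p over this level.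

Two chemists part here. The first looks at the end state. Delta, alpha, zeta and theta hold the same charges, and delta is the dusk mixture, so she expects them all near 41.0 %. The second looks at the level substrate meets. In delta it starts at 1.50 charges, above the even-split level, while in zeta it starts from nothing.

The forecast is the second chemist's: 39.5 % for alpha, 41 % for delta, 65 % for zeta, 39 % for theta, best zeta. Its ground: “substrate mostly converts before partner builds up”.

Zeta gives 75.6 %, above its forecast by 11 percentage points. Delta gives 41.2 %, alpha 38.5 % and theta 37.6 %. These flasks, with partner standing ready as substrate comes, lie within 3.6 points, and that is the first chemist's region.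

    target ⇌ isomer of the product (K = 0.200, k = 0.00680 s⁻¹)
    substrate ⇌ intermediate A (K = 1.00, k = 0.00290 s⁻¹)
    intermediate B → decomposed reagent (k = 7.20 × 10⁻⁴ s⁻¹)
    substrate → intermediate C (k = 0.00150 s⁻¹)
    intermediate C → target (k = 0.00250 s⁻¹)
    intermediate A ⇌ intermediate D (K = 2.20, k = 3.60 × 10⁻⁴ s⁻¹)
    substrate → target (k = 0.00140 s⁻¹)
    substrate + partner ⇌ intermediate B (K = 530 L mol⁻¹, k = 1.10 L mol⁻¹ s⁻¹)

Zeta ends with 75.6 % target, so 24.4 % of the charge stands outside target, which is what the even-split level counts as lost. By that rule, zeta's ratio reads as an average of 0.244 charges of partner met by substrate, under that level. Its neighbour feeds 0.0037 M of partner instead. Scaled with the feed, the level becomes 0.0602, the share outside target 7.36 %, and target 92.6 %. The neighbour flask gives 79.8 % target, with 16.0 % isomer of the product and 2.27 % decomposed reagent.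

(The readings come from a simulation with constants of no real substance, noise included.)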